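## Retrosynthetic overview

1. Target 21 ⇐ global hydrogenolysis of the hexabenzyl bis(benzylic acetate) 20 ⇐ twofold aldol addition of the bis-enolate of bis(3-benzyloxy-γ-butyrolactone) 16 to two molecules of O-benzylvanillin 17. This forms both C3–C(benzylic) bonds and both quaternary C3 centres, anti to the C4 arylmethyl group.
2. 16 ⇐ enolate hydroxylation and O-benzylation of the C2-symmetric bis(β-arylmethyl-γ-butyrolactone) 13.
3. 13 ⇐ twofold Evans alkylation of the succinate imide 9 with the biaryl bis(benzylic bromide) 5 (sets both C4 centres), then reductive auxiliary removal and lactonisation.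
4. 5 ⇐ dehydrodivanillin 2 ⇐ oxidative dimerisation of vanillin 1.
5. Ring order: the biaryl bond is made first (step 1, arene rings bought); the two lactone rings are closed together in step 8; no other ring is formed.

Assumption: the lactone is numbered O1, C2 (C=O), C3, C4, C5 throughout, and the biaryl axis (only two ortho substituents) is taken as freely rotating, so the four carbon stereocentres alone define the target, which is (3R,3'R,4R,4'R).

## Route

Step 1
Reactants: 1 vanillin (two molecules)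
Product: 2 dehydrodivanillin (6,6'-dihydroxy-5,5'-dimethoxybiphenyl-3,3'-dicarbaldehyde)
Conditions: FeSO4·7H2O (cat.), Na2S2O8 (0.55 equiv), H2O, 50 °C
Reagents that add atoms: none
Why: Oxidative phenol coupling, in which persulfate-derived radicals oxidise the phenol to a phenoxyl radical that dimerises at its only free ortho position (C5), and the insoluble dimer precipitates before over-oxidation; no stereocentre is formed.

Step 2
Reactants: 2 dehydrodivanillin
Product: 3 6,6'-bis(benzyloxy)-5,5'-dimethoxybiphenyl-3,3'-dicarbaldehyde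
Conditions: BnBr, K2CO3, DMF, 70 °C
Reagents that add atoms: benzyl bromide, BrCc1ccccc1
Why: Williamson etherification of both phenols, which masks them against every base used later and lets all protecting groups fall in one final hydrogenolysis.

Step 3
Reactants: 3 dibenzyl dialdehyde
Product: 4 [6,6'-bis(benzyloxy)-5,5'-dimethoxybiphenyl-3,3'-diyl]dimethanol
Conditions: NaBH4, THF/MeOH, 0 °C → rt
Reagents that add atoms: none
Why: Plain borohydride reduction of two aryl aldehydes to benzylic alcohols, with aryl ethers inert.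

Step 4
Reactants: 4 diol
Product: 5 2,2'-bis(benzyloxy)-5,5'-bis(bromomethyl)-3,3'-dimethoxybiphenyl
Conditions: PBr3, CH2Cl2, 0 °C, used at once
Reagents that add atoms: phosphorus tribromide, BrP(Br)Br
Why: Bromination of an electron-rich benzylic alcohol via its phosphite ester is fast at 0 °C, and the labile dibromide is carried directly into the alkylation.

Step 5
Reactants: 6 mono-tert-butyl succinate; 7 (4S)-4-benzyl-1,3-oxazolidin-2-one
Product: 9 tert-butyl 4-[(4S)-4-benzyl-2-oxo-1,3-oxazolidin-3-yl]-4-oxobutanoate, via mixed pivalic anhydride 8 (not isolated)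
Conditions: PivCl, Et3N, THF, −20 °C; then 7, LiCl, rt
Reagents that add atoms: none
Why: N-acylation of the Evans auxiliary through a mixed anhydride, with the oxazolidinone attacking the unhindered succinyl carbonyl and not the pivaloyl one.

Step 6
Reactants: 9 succinate imide (2.6 equiv); 5 dibromide
Product: 11 di-tert-butyl (3S,3'S)-4,4'-[6,6'-bis(benzyloxy)-5,5'-dimethoxybiphenyl-3,3'-diyl]bis{3-[(4S)-4-benzyl-2-oxo-1,3-oxazolidine-3-carbonyl]butanoate}, via imide sodium enolate 10 (not isolated)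
Conditions: NaN(SiMe3)2, THF, −78 °C; then 5, −78 → −20 °C
Reagents that add atoms: none
Why: Twofold Evans asymmetric alkylation, in which only the more acidic imide α-CH2 is deprotonated to the chelated Z-enolate and the benzylic bromide enters on the face opposite the auxiliary's benzyl group, setting both new centres as S (these become C4 and C4'), with minor diastereomers removable by chromatography because the auxiliary is still attached.

Step 7
Reactants: 11 bis-imide
Product: 12 di-tert-butyl (3S,3'S)-4,4'-[6,6'-bis(benzyloxy)-5,5'-dimethoxybiphenyl-3,3'-diyl]bis[3-(hydroxymethyl)butanoate]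
Conditions: LiBH4, H2O (2 equiv), THF, 0 °C
Reagents that add atoms: none
Why: Reductive cleavage of the activated imide carbonyl to the primary alcohol, with the hindered tert-butyl esters untouched at 0 °C, the auxiliary recovered and the stereocentre (not α to any remaining acidic position) unaffected.

Step 8
Reactants: 12 bis(hydroxy ester)
Product: 13 (4S,4'S)-4,4'-{[6,6'-bis(benzyloxy)-5,5'-dimethoxybiphenyl-3,3'-diyl]bis(methylene)}bis(dihydrofuran-2(3H)-one)
Conditions: p-TsOH·H2O (10 mol %), toluene, 80 °C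
Reagents that add atoms: none
Why: Acid-catalysed lactonisation of a γ-hydroxy tert-butyl ester (loss of the tert-butyl group as isobutene), driven by five-membered ring formation, closes both lactones at once without touching C4.

Step 9
Reactants: 13 bis-lactone
Product: 15 (3S,3'S,4R,4'R)-4,4'-{[6,6'-bis(benzyloxy)-5,5'-dimethoxybiphenyl-3,3'-diyl]bis(methylene)}bis(3-hydroxydihydrofuran-2(3H)-one), via lactone bis(sodium enolate) 14 (not isolated)
Conditions: NaN(SiMe3)2 (2.4 equiv), THF, −78 °C; then trans-2-(phenylsulfonyl)-3-phenyloxaziridine (3 equiv), −78 °C; AcOH quench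
Reagents that add atoms: trans-2-(phenylsulfonyl)-3-phenyloxaziridine, O=S(=O)(c1ccccc1)N1OC1c1ccccc1
Why: Davis enolate oxidation, in which the oxaziridine delivers oxygen anti to the C4 arylmethyl group to give mainly the trans alcohols, and since C3 is planarised again in step 11 its epimer ratio is immaterial and the mixture is carried on.

Step 10
Reactants: 15 bis(3-hydroxy lactone)
Product: 16 (3S,3'S,4R,4'R)-4,4'-{[6,6'-bis(benzyloxy)-5,5'-dimethoxybiphenyl-3,3'-diyl]bis(methylene)}bis[3-(benzyloxy)dihydrofuran-2(3H)-one]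
Conditions: Ag2O, BnBr, 4 Å MS, CH2Cl2, rt, dark
Reagents that add atoms: benzyl bromide, BrCc1ccccc1
Why: Silver-oxide-mediated Williamson benzylation of an α-hydroxy lactone under neutral conditions, which avoids both strong base at the lactone and strong acid next to the electron-rich arenes.

Step 11
Reactants: 16 bis(3-benzyloxy lactone); 17 4-(benzyloxy)-3-methoxybenzaldehyde (3 equiv)
Product: 19 (3S,3'S,4R,4'R)-4,4'-{[6,6'-bis(benzyloxy)-5,5'-dimethoxybiphenyl-3,3'-diyl]bis(methylene)}bis{3-(benzyloxy)-3-[[4-(benzyloxy)-3-methoxyphenyl](hydroxy)methyl]dihydrofuran-2(3H)-one} as a mixture of carbinol epimers, via benzyloxylactone bis(lithium enolate) 18 (not isolated)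
Conditions: LiN(iPr)2 (2.5 equiv), THF, −78 °C; then 17, −78 °C, 1 h; AcOH quench at −78 °C
Reagents that add atoms: none
Why: Twofold directed aldol addition of a lithium α-alkoxy lactone enolate, in which the aldehyde adds to the planar C3 on the face anti to the C4 arylmethyl group, so the new C–C bond is trans to it and the oxygen cis, which is the C3 configuration of the target (the carbinol centres are removed in step 13).

Step 12
Reactants: 19 bis-aldol adduct
Product: 20 bis(benzylic acetate) of 19 (both secondary hydroxyls acetylated; C3 and C4 unchanged)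
Conditions: Ac2O, pyridine, DMAP (cat.), CH2Cl2, 0 °C → rt
Reagents that add atoms: acetic anhydride, CC(=O)OC(C)=O
Why: DMAP-catalysed acylation turns the benzylic hydroxyls into better leaving groups for hydrogenolysis, blocks retro-aldol cleavage, and cannot cause elimination because C3 is quaternary.

Step 13
Reactants: 20 bis(benzylic acetate)
Product: 21 bis-5,5-nortrachelogenin, (3R,3'R,4R,4'R)-4,4'-[(6,6'-dihydroxy-5,5'-dimethoxybiphenyl-3,3'-diyl)bis(methylene)]bis[3-hydroxy-3-(4-hydroxy-3-methoxybenzyl)dihydrofuran-2(3H)-one]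
Conditions: H2 (3 bar), Pd(OH)2/C, THF/EtOH (1:1), AcOH (5 %), rt
Reagents that add atoms: none
Why: Heterogeneous hydrogenolysis cleaves the six O-benzyl bonds and the two benzylic C–OAc bonds (activated by the para oxygen), while the lactones, the non-benzylic tertiary C3–O bonds and all four stereocentres are untouched.

## Compound list

1 | vanillin (4-hydroxy-3-methoxybenzaldehyde) | COc1cc(C=O)ccc1O | starting material
2 | dehydrodivanillin, 6,6'-dihydroxy-5,5'-dimethoxybiphenyl-3,3'-dicarbaldehyde | COc1cc(C=O)cc(-c2cc(C=O)cc(OC)c2O)c1O | intermediate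
3 | 6,6'-bis(benzyloxy)-5,5'-dimethoxybiphenyl-3,3'-dicarbaldehyde | COc1cc(C=O)cc(-c2cc(C=O)cc(OC)c2OCc2ccccc2)c1OCc1ccccc1 | intermediate
4 | [6,6'-bis(benzyloxy)-5,5'-dimethoxybiphenyl-3,3'-diyl]dimethanol | COc1cc(CO)cc(-c2cc(CO)cc(OC)c2OCc2ccccc2)c1OCc1ccccc1 | intermediate
5 | 2,2'-bis(benzyloxy)-5,5'-bis(bromomethyl)-3,3'-dimethoxybiphenyl | COc1cc(CBr)cc(-c2cc(CBr)cc(OC)c2OCc2ccccc2)c1OCc1ccccc1 | intermediate
6 | mono-tert-butyl succinate (4-tert-butoxy-4-oxobutanoic acid) | CC(C)(C)OC(=O)CCC(=O)O | starting material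
7 | (4S)-4-benzyl-1,3-oxazolidin-2-one | O=C1N[C@@H](Cc2ccccc2)CO1 | starting material
8 | 4-tert-butoxy-4-oxobutanoic pivalic anhydride (not isolated) | CC(C)(C)OC(=O)CCC(=O)OC(=O)C(C)(C)C | intermediate
9 | tert-butyl 4-[(4S)-4-benzyl-2-oxo-1,3-oxazolidin-3-yl]-4-oxobutanoate | CC(C)(C)OC(=O)CCC(=O)N1[C@@H](Cc2ccccc2)COC1=O | intermediate
10 | sodium (Z)-enolate of 9 (not isolated) | CC(C)(C)OC(=O)C/C=C(\[O-])N1[C@@H](Cc2ccccc2)COC1=O.[Na+] | intermediate
11 | di-tert-butyl (3S,3'S)-4,4'-[6,6'-bis(benzyloxy)-5,5'-dimethoxybiphenyl-3,3'-diyl]bis{3-[(4S)-4-benzyl-2-oxo-1,3-oxazolidine-3-carbonyl]butanoate} | CC(C)(C)OC(=O)C[C@H](Cc1cc(OC)c(OCc2ccccc2)c(-c2cc(C[C@@H](CC(=O)OC(C)(C)C)C(=O)N3[C@@H](Cc4ccccc4)COC3=O)cc(OC)c2OCc2ccccc2)c1)C(=O)N1[C@@H](Cc2ccccc2)COC1=O | intermediate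
12 | di-tert-butyl (3S,3'S)-4,4'-[6,6'-bis(benzyloxy)-5,5'-dimethoxybiphenyl-3,3'-diyl]bis[3-(hydroxymethyl)butanoate] | CC(C)(C)OC(=O)C[C@H](Cc1cc(OC)c(OCc2ccccc2)c(-c2cc(C[C@@H](CC(=O)OC(C)(C)C)CO)cc(OC)c2OCc2ccccc2)c1)CO | intermediate
13 | (4S,4'S)-4,4'-{[6,6'-bis(benzyloxy)-5,5'-dimethoxybiphenyl-3,3'-diyl]bis(methylene)}bis(dihydrofuran-2(3H)-one) | O=C1C[C@H](Cc2cc(OC)c(OCc3ccccc3)c(-c3cc(C[C@@H]4COC(=O)C4)cc(OC)c3OCc3ccccc3)c2)CO1 | intermediate
14 | bis(sodium enolate) of 13 (not isolated) | [Na+].[Na+].[O-]C1=C[C@H](Cc2cc(OC)c(OCc3ccccc3)c(-c3cc(C[C@@H]4COC([O-])=C4)cc(OC)c3OCc3ccccc3)c2)CO1 | intermediate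
15 | (3S,3'S,4R,4'R)-4,4'-{[6,6'-bis(benzyloxy)-5,5'-dimethoxybiphenyl-3,3'-diyl]bis(methylene)}bis(3-hydroxydihydrofuran-2(3H)-one), major trans isomer, C3 epimers carried along | O=C1[C@@H](O)[C@H](Cc2cc(OC)c(OCc3ccccc3)c(-c3cc(C[C@@H]4COC(=O)[C@H]4O)cc(OC)c3OCc3ccccc3)c2)CO1 | intermediate
16 | (3S,3'S,4R,4'R)-4,4'-{[6,6'-bis(benzyloxy)-5,5'-dimethoxybiphenyl-3,3'-diyl]bis(methylene)}bis[3-(benzyloxy)dihydrofuran-2(3H)-one] | O=C1[C@@H](OCc2ccccc2)[C@H](Cc2cc(OC)c(OCc3ccccc3)c(-c3cc(C[C@@H]4COC(=O)[C@H]4OCc4ccccc4)cc(OC)c3OCc3ccccc3)c2)CO1 | intermediate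
17 | 4-(benzyloxy)-3-methoxybenzaldehyde (O-benzylvanillin) | COc1cc(C=O)ccc1OCc1ccccc1 | starting material
18 | bis(lithium enolate) of 16 (not isolated) | [Li+].[Li+].[O-]C1=C(OCc2ccccc2)[C@H](Cc2cc(OC)c(OCc3ccccc3)c(-c3cc(C[C@@H]4COC([O-])=C4OCc4ccccc4)cc(OC)c3OCc3ccccc3)c2)CO1 | intermediate
19 | (3S,3'S,4R,4'R)-4,4'-{[6,6'-bis(benzyloxy)-5,5'-dimethoxybiphenyl-3,3'-diyl]bis(methylene)}bis{3-(benzyloxy)-3-[[4-(benzyloxy)-3-methoxyphenyl](hydroxy)methyl]dihydrofuran-2(3H)-one}, both carbinol configurations | COc1cc(C(O)[C@]2(OCc3ccccc3)C(=O)OC[C@H]2Cc2cc(OC)c(OCc3ccccc3)c(-c3cc(C[C@@H]4COC(=O)[C@@]4(OCc4ccccc4)C(O)c4ccc(OCc5ccccc5)c(OC)c4)cc(OC)c3OCc3ccccc3)c2)ccc1OCc1ccccc1 | intermediate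
20 | bis(benzylic acetate) of 19, (3S,3'S,4R,4'R), both carbinol configurations | COc1cc(C(OC(C)=O)[C@]2(OCc3ccccc3)C(=O)OC[C@H]2Cc2cc(OC)c(OCc3ccccc3)c(-c3cc(C[C@@H]4COC(=O)[C@@]4(OCc4ccccc4)C(OC(C)=O)c4ccc(OCc5ccccc5)c(OC)c4)cc(OC)c3OCc3ccccc3)c2)ccc1OCc1ccccc1 | intermediate
21 | bis-5,5-nortrachelogenin, (3R,3'R,4R,4'R)-4,4'-[(6,6'-dihydroxy-5,5'-dimethoxybiphenyl-3,3'-diyl)bis(methylene)]bis[3-hydroxy-3-(4-hydroxy-3-methoxybenzyl)dihydrofuran-2(3H)-one] | COc1cc(C[C@]2(O)C(=O)OC[C@H]2Cc2cc(OC)c(O)c(-c3cc(C[C@@H]4COC(=O)[C@@]4(O)Cc4ccc(O)c(OC)c4)cc(OC)c3O)c2)ccc1O | target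

## Step count and risks

Total step count: 13. Longest linear sequence: 12 steps (steps 1–4 and 6–13 from vanillin; step 5 is a one-step branch).

The three steps most likely to fail:

**Step 11** (twofold aldol of a tetrasubstituted enolate with an electron-rich aldehyde; retro-aldol and incomplete double addition are the dangers). The fallback replaces the reversible aldol by an irreversible enolate alkylation; it sets out from 15 and 17 and comes back to the route at 21. Aldehyde 17 is reduced (NaBH4, MeOH) to [4-(benzyloxy)-3-methoxyphenyl]methanol F1, which is brominated (PBr3, Et2O, 0 °C) to 4-(benzyloxy)-3-methoxybenzyl bromide F2. The fourfold lithiated alkoxide enolate of 15 (LiN(iPr)2, 4.4 equiv, THF/DMPU, −78 → −30 °C) is then C-alkylated by F2, again anti to the C4 arylmethyl group, to give the tetra-O-benzyl ether of the target with free tertiary hydroxyls F3. Hydrogenolysis (H2, Pd/C, THF/EtOH) removes the four benzyl groups and gives 21; steps 10 and 12 are then not needed.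

**Step 13** (eight hydrogenolyses in one pot, the hindered benzylic acetates being the slow ones; a quinone methide formed after debenzylation could be trapped instead of reduced). The fallback removes the benzylic oxygen by a radical route before any debenzylation; it sets out from 19 and comes back at 21. Compound 19 is treated with 1,1'-thiocarbonyldiimidazole (DMAP, 1,2-dichloroethane, 60 °C) to give the bis[O-(imidazol-1-ylcarbonothioyl)] derivative of 19 F4. Barton–McCombie reduction (Bu3SnH, AIBN, toluene, 100 °C) gives the hexa-O-benzyl ether of the target F5. The remaining plain O-debenzylation (H2, Pd(OH)2/C, THF/EtOH) then gives 21.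

**Step 6** (twofold alkylation with a labile bis(benzylic bromide); both ends must react and the sodium enolate must not decompose). The fallback builds the C4 centres by condensation and asymmetric hydrogenation; it sets out from 3 and comes back at 13. Twofold Stobbe condensation of 3 with dimethyl succinate (NaOMe, MeOH, reflux, then acid) gives the (3E,3'E)-bis[3-(methoxycarbonyl)but-3-enoic acid] F6. Asymmetric hydrogenation (H2 5 bar, [Rh(cod)(Et-DuPhos)]BF4 with the ligand antipode that delivers the S product, Et3N, MeOH) gives the (3S,3'S)-bis[3-(methoxycarbonyl)butanoic acid] F7. Selective reduction of the ester beside the carboxylate (KOH; CaCl2/NaBH4, EtOH, 0 °C → rt; then HCl) with spontaneous lactonisation gives 13. The weakness of this detour is that any meso isomer from imperfect enantioselectivity is hard to separate, which is why the auxiliary route is the first choice.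

## Further compounds

F1 | step 11 | [4-(benzyloxy)-3-methoxyphenyl]methanol | COc1cc(CO)ccc1OCc1ccccc1
F2 | step 11 | 4-(benzyloxy)-3-methoxybenzyl bromide | COc1cc(CBr)ccc1OCc1ccccc1
F3 | step 11 | (3R,3'R,4R,4'R)-4,4'-{[6,6'-bis(benzyloxy)-5,5'-dimethoxybiphenyl-3,3'-diyl]bis(methylene)}bis{3-[4-(benzyloxy)-3-methoxybenzyl]-3-hydroxydihydrofuran-2(3H)-one} | COc1cc(C[C@]2(O)C(=O)OC[C@H]2Cc2cc(OC)c(OCc3ccccc3)c(-c3cc(C[C@@H]4COC(=O)[C@@]4(O)Cc4ccc(OCc5ccccc5)c(OC)c4)cc(OC)c3OCc3ccccc3)c2)ccc1OCc1ccccc1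
F4 | step 13 | bis[O-(imidazol-1-ylcarbonothioyl)] derivative of 19, (3S,3'S,4R,4'R), both carbinol configurations | COc1cc(C(OC(=S)n3ccnc3)[C@]2(OCc3ccccc3)C(=O)OC[C@H]2Cc2cc(OC)c(OCc3ccccc3)c(-c3cc(C[C@@H]4COC(=O)[C@@]4(OCc4ccccc4)C(OC(=S)n4ccnc4)c4ccc(OCc5ccccc5)c(OC)c4)cc(OC)c3OCc3ccccc3)c2)ccc1OCc1ccccc1
F5 | step 13 | (3R,3'R,4R,4'R)-4,4'-{[6,6'-bis(benzyloxy)-5,5'-dimethoxybiphenyl-3,3'-diyl]bis(methylene)}bis{3-(benzyloxy)-3-[4-(benzyloxy)-3-methoxybenzyl]dihydrofuran-2(3H)-one} | COc1cc(C[C@]2(OCc3ccccc3)C(=O)OC[C@H]2Cc2cc(OC)c(OCc3ccccc3)c(-c3cc(C[C@@H]4COC(=O)[C@@]4(OCc4ccccc4)Cc4ccc(OCc5ccccc5)c(OC)c4)cc(OC)c3OCc3ccccc3)c2)ccc1OCc1ccccc1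
F6 | step 6 | (3E,3'E)-4,4'-[6,6'-bis(benzyloxy)-5,5'-dimethoxybiphenyl-3,3'-diyl]bis[3-(methoxycarbonyl)but-3-enoic acid] | COC(=O)/C(CC(=O)O)=C/c1cc(OC)c(OCc2ccccc2)c(-c2cc(/C=C(\CC(=O)O)C(=O)OC)cc(OC)c2OCc2ccccc2)c1
F7 | step 6 | (3S,3'S)-4,4'-[6,6'-bis(benzyloxy)-5,5'-dimethoxybiphenyl-3,3'-diyl]bis[3-(methoxycarbonyl)butanoic acid] | COC(=O)[C@H](CC(=O)O)Cc1cc(OC)c(OCc2ccccc2)c(-c2cc(C[C@@H](CC(=O)O)C(=O)OC)cc(OC)c2OCc2ccccc2)c1
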